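**Remark on the chemistry:** 3,5-bis(benzyloxy)phenol (1) is taken as a purchasable starting material. Diketo ester 8 exists largely as its chelated enol and is drawn as the triketo tautomer. The target has no stereocentre, so none has to be set.

## The problem

The target is a depside made of two copies of one unit, 2,4-dihydroxy-6-(2-oxoheptyl)benzoic acid. The carboxyl of ring A (the acyl ring) is esterified to the C4 oxygen of ring B, and ring B keeps its own C1 carboxyl and C2 hydroxyl free. There is no stereocentre and no ring to close, so the difficulty lies in the substitution pattern and in the order of functional-group operations. Each ring is a 1,2,3,5-tetrasubstituted benzene in which the carboxyl carbon C1 is wedged between the oxygen-bearing C2 and C6, which carries CH2C(=O)C5H11. The two copies must be told apart late: ring A enters the coupling with a free carboxyl and masked phenols, ring B with a masked carboxyl and a free C4 hydroxyl. The ketone lies 1,5 to the carboxyl carbon, so any activation of the acid, and strong acid or base in general, closes the enol lactone (an isocoumarin). The benzylic CH2 between arene and ketone is acidic, the aryl ester does not survive hydroxide, alkoxide or amines, and the free β-resorcylic acid loses CO2 on heating. The feature that makes the key step possible is that C1 and C6 are ortho neighbours that both carry carbon substituents, and that C1 sits beside the oxygenated C2. This pair of ring carbons maps onto the triple bond of a 3,5-dioxygenated benzyne whose flanking oxygen orients the addition, so both C–C bonds can come from insertion of the aryne into one C–C bond of an acyclic dicarbonyl chain.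

## Retrosynthesis

**19 ⇒ 18 ⇒ 17 (unmasking only).** The last two operations cut no skeletal bond. The three O–benzyl bonds of 18 (two ethers on ring A, the ester on ring B) are removed last by hydrogenolysis, which is neutral and leaves the depside ester and both ketones alone. One step earlier the two dioxolanes of 17 are hydrolysed while the ring B carboxyl is still a benzyl ester, so the acid catalyst never meets a free keto acid. Methyl ethers or a methyl ester would need Lewis acids or hydroxide that the aryl ester cannot tolerate. The forward steps must leave the benzylic ketones unreduced and must not trigger enol-lactone closure.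

**17 ⇒ 14 + 16 (depside ester C–O bond).** Cutting the aryl ester divides the molecule into two halves of almost equal size that differ only in protection. Acid 14 carries benzyl ethers and a dioxolane; phenol 16 carries a benzyl ester, a dioxolane and two free hydroxyls. The dioxolane in 14 is necessary, because an activated 2-(2-oxoalkyl)benzoic acid would lactonise instead of acylating a phenol. In 16 the C2 hydroxyl is chelated to the ester carbonyl and flanked by it, so the forward acylation is expected at the C4 hydroxyl without further protection.

**16 ⇒ 15 ⇒ 14 (both halves from one acid).** Phenol partner 16 is traced to acid 14 itself: hydrogenolysis of the two benzyl ethers gives dihydroxy acid 15, and alkylation of its carboxylate gives 16. This costs two steps but saves a second arene synthesis. The forward alkylation must touch only the carboxylate, which a bicarbonate base secures.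

**14 ⇒ 12 ⇒ 11 (carboxyl from a glyoxylate; ketal).** The carboxyl of 14 is derived from the aryl glyoxylate of 12 by hydrolysis and oxidative loss of the ester carbon, and the dioxolane of 12 from the ketone of 11. The one-carbon detour is accepted because the insertion needs a ketone as the acyl acceptor. A malonate-type partner would deliver the benzoate directly, but only with an acetate side chain that must then be built up. Ketalising before the oxidation means that a free ketone and a free carboxyl never coexist and that no enolisable ketone meets alkaline peroxide. The ketalisation must discriminate the dialkyl ketone from the hindered, ester-deactivated glyoxylate ketone.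

**11 ⇒ 5 + 8 through aryne 9 (key disconnection).** Two bonds are cut: ring C6–CH2 and ring C1–C(=O). Both substituents are traced to the C2–C3 bond of diketo ester 8, into which aryne 9 (from silyl triflate 5) is inserted. The alternative is stepwise substitution of a resorcylate (lateral metalation and acylation of an ortho methyl group). That route passes through the enol lactone and fixes the protecting groups early. The insertion instead delivers the side chain as an open ketone and the carboxyl in masked form. The precursors are a symmetrically oxygenated arene and a C9 chain. The forward reaction must add the enolate carbon to the aryne carbon remote from the flanking benzyloxy group and must close the aryl anion onto the C2 ketone rather than onto the C4 ketone or the ester.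

**8 ⇒ 6 + 7 and 5 ⇒ 3 ⇒ 2 ⇒ 1.** Diketo ester 8 comes from 2-heptanone 6 and diethyl oxalate 7 by cutting the C3–C2 bond (Claisen condensation at the methyl group). Silyl triflate 5 is traced through silyl ether 3 and bromophenol 2 to phenol 1: the C–Si bond arises by O-to-C silyl shift after bromine–lithium exchange, and the bromine is placed ortho to the hydroxyl of 1.

## Roads not taken

**Alternative 1:** The ring is built de novo by cutting ring bonds C1–C2 and C5–C6. In the forward direction 1-methoxy-1,3-bis(trimethylsilyloxy)buta-1,3-diene A2 and benzyl 4-(2-pentyl-1,3-dioxolan-2-yl)but-2-ynoate A3 combine on heating. The cycloadduct aromatises by loss of methanol and is desilylated to benzyl 2,4-dihydroxy-6-[(2-pentyl-1,3-dioxolan-2-yl)methyl]benzoate A1, which is the same compound as 16.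
- Merits: A1 arrives with free phenols, benzyl ester and ketal already in place, with no bromination, no aryne precursor and no protecting-group removal. The reaction type (silyloxydiene plus acetylenic ester) is known, and the polarisation of both partners fixes the orientation.
- Weak points: A3 needs its own synthesis of several steps. A β-alkylated ynoate is a sluggish dienophile. Its propargylic CH2 can isomerise to the allenoate. The dioxolane must survive heating with silyl species.
- The decisive limitation is that only the ring B half is delivered. The ring A half needs benzyl ethers and a free carboxyl, which from A1 would mean benzylating a chelated hydroxyl and then cleaving a benzyl ester beside benzyl ethers, so a second ynoate ester series would be required.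
- Comparison: for the ring B partner this road is shorter than the chosen plan and rests on better precedent. The chosen plan sets against this that the single intermediate 14 feeds both halves and that the aryne route carries benzyl ethers from the start.

**Alternative 2:** The ring C6–C bond and the lactone C–O bond are cut. 2,4-Bis(benzyloxy)benzoic acid A5 and dimethylsulfoxonium 2-oxoheptylide A6 react under [Cp*RhCl2]2, AgSbF6 and NaOAc (trivalent rhodium, carboxylate-directed C–H activation, carbene insertion, cyclodehydration) to give 6,8-bis(benzyloxy)-3-pentyl-1H-isochromen-1-one A4.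
- Merits: this is the shortest access to the carbon skeleton. The regiochemistry is unambiguous because A5 has a single free ortho C–H. The method is catalytic and precedented for benzoic acids.
- Weak points: A4 is the enol lactone that the target's units must avoid. Opening it with hydroxide gives the salt of 2,4-bis(benzyloxy)-6-(2-oxoheptyl)benzoic acid A7, which recloses on acidification or activation. To go on, the ketone would have to be ketalised in the presence of a free carboxyl, or the carboxylate alkylated in situ, for both halves.
- Comparison: in step count to the arene and in precedent for the C–C bond formation this road is better than the chosen plan. The chosen plan sets against this that the chain arrives as an open ketone while the carboxyl is still a glyoxylate ester, so the ketal can be installed before a free ketone and a free carboxyl ever coexist.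

**Alternative 3:** The ring C1–C6 bond is cut in a biomimetic sense. KOH in methanol opens 4-hydroxy-6-[2-oxo-3-(2-pentyl-1,3-dioxolan-2-yl)propyl]-2H-pyran-2-one A9 to potassium 3,5,7-trioxo-8-(2-pentyl-1,3-dioxolan-2-yl)octanoate A10. Its C2 adds to the C7 ketone, and loss of water gives 2,4-dihydroxy-6-[(2-pentyl-1,3-dioxolan-2-yl)methyl]benzoic acid A8, the same compound as 15.
- Merits: no oxygen protecting group is needed, and A8 is one alkylation away from 16.
- Weak points: the folding mode is not secured. A10 can also close by Claisen acylation to an acylphloroglucinol or return to a pyrone. Its C7 ketone has the ketal carbon in the β position, so base can open the dioxolane by β-elimination. A9 itself needs a multistep assembly. As in Alternative 1, only the ring B half is served, since the ring A half would need perbenzylation and cleavage of a hindered ester.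
- Comparison: in protecting-group economy for ring B this road is better. The chosen plan sets against this an orientation fixed by aryne polarisation instead of by competing enolate cyclisations, and direct access to the ring A partner 14.

Key step: step 5

## Route

Step 1
Reactants: 1 3,5-bis(benzyloxy)phenol
Product: 2 2-bromo-3,5-bis(benzyloxy)phenol
Conditions: NBS (1.0 equiv), i-Pr2NH (cat.), CH2Cl2, −78 °C to −20 °C
Reagents that add atoms: N-bromosuccinimide, O=C1CCC(=O)N1Br
Why: Electrophilic aromatic bromination; the amine–NBS system delivers bromine ortho to the free hydroxyl by hydrogen bonding, and the position between the two benzyloxy groups is the more hindered one, so C2 should be brominated preferentially.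

Step 2
Reactants: 2 2-bromo-3,5-bis(benzyloxy)phenol
Product: 3 [2-bromo-3,5-bis(benzyloxy)phenoxy]trimethylsilane
Conditions: HMDS, THF, 70 °C; concentrate
Reagents that add atoms: hexamethyldisilazane, C[Si](C)(C)N[Si](C)(C)C
Why: O-Silylation of a phenol with hexamethyldisilazane; ammonia is the only by-product, so the crude silyl ether can be used after evaporation.

Step 3
Reactants: 3 [2-bromo-3,5-bis(benzyloxy)phenoxy]trimethylsilane
Product: 5 3,5-bis(benzyloxy)-2-(trimethylsilyl)phenyl trifluoromethanesulfonate, via lithium 3,5-bis(benzyloxy)-2-(trimethylsilyl)phenoxide 4 (not isolated)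
Conditions: n-BuLi, THF, −100 °C to −78 °C; then Tf2O, −100 °C to rt
Reagents that add atoms: trifluoromethanesulfonic anhydride, O=S(=O)(OS(=O)(=O)C(F)(F)F)C(F)(F)F; n-butyllithium, [Li]CCCC (lithium of 4 only)
Why: Bromine–lithium exchange followed by retro-Brook (O-to-C) silyl migration gives phenoxide 4, which is triflated in the same flask; exchange at −100 °C is far faster than metalation of the benzyl ethers.

Step 4
Reactants: 6 2-heptanone; 7 diethyl oxalate
Product: 8 ethyl 2,4-dioxononanoate
Conditions: NaOEt, EtOH, 0 °C to rt; then cold aq. HCl
Reagents that add atoms: none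
Why: Crossed Claisen condensation; diethyl oxalate cannot enolise, and under equilibrating conditions the methyl group of the ketone is acylated, the stable chelated enolate of the product driving the reaction.

Step 5
Reactants: 5 3,5-bis(benzyloxy)-2-(trimethylsilyl)phenyl trifluoromethanesulfonate; 8 ethyl 2,4-dioxononanoate
Product: 11 ethyl 2-[2,4-bis(benzyloxy)-6-(2-oxoheptyl)phenyl]-2-oxoacetate, via 3,5-bis(benzyloxy)benzyne 9 (not isolated), via caesium benzocyclobutenoxide adduct 10 (not isolated)
Conditions: CsF (3 equiv), 8 (1.5 equiv), MeCN, 80 °C
Reagents that add atoms: caesium fluoride, [Cs+].[F-] (counter-ion of 10 only; no atom of it reaches 11)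
Why: Proposed new method: fluoride removes the silyl group of 5 and triflate leaves to give aryne 9; the caesium enolate of 8 adds through C3 to the aryne carbon remote from the flanking benzyloxy group, so that the aryl anion develops on the carbon next to oxygen, where the C–O bond stabilises it inductively. This anion closes onto the adjacent C2 ketone (4-exo-trig) to give benzocyclobutenoxide 10, which opens by cleavage of the old C2–C3 bond and releases the benzylic ketone enolate, protonated by the excess of 8. The closest known reaction type is the aryne acyl-alkylation of β-keto esters and 1,3-diketones by formal insertion into the C–C(=O) bond; a 2,4-diketo ester has not been used as the partner. No ring remains in the product, since the four-membered ring is closed and reopened in the same event, and no stereocentre survives, because the two centres of 10 end as CH2 and C=O. Two selectivities are needed. Regioselectivity comes from the benzyloxy group beside the triple bond, which polarises and distorts the aryne so that carbon nucleophiles attack the far carbon. Chemoselectivity of the aryl anion for C2 over the C4 ketone and over the ester carbon (a five-membered Parham-type closure) rests on C2 being the most electrophilic carbonyl, activated by the neighbouring ester, and the one bound directly to C3. The excess of the acidic diketo ester buffers the medium so that the released enolate is quenched before it can condense with the glyoxylate.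

Step 6
Reactants: 11 ethyl 2-[2,4-bis(benzyloxy)-6-(2-oxoheptyl)phenyl]-2-oxoacetate
Product: 12 ethyl 2-{2,4-bis(benzyloxy)-6-[(2-pentyl-1,3-dioxolan-2-yl)methyl]phenyl}-2-oxoacetate
Conditions: 1,2-bis(trimethylsilyloxy)ethane, TMSOTf (cat.), CH2Cl2, −78 °C to −20 °C; pyridine quench
Reagents that add atoms: 1,2-bis(trimethylsilyloxy)ethane, C[Si](C)(C)OCCO[Si](C)(C)C
Why: Silyl-triflate-catalysed dioxolane formation under aprotic, kinetic conditions; the dialkyl ketone reacts, whereas the glyoxylate ketone is flanked by two ortho substituents and its oxocarbenium ion is destabilised by the adjacent ester. The low temperature and absence of protic acid disfavour enolisation and hence aldol closure.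

Step 7
Reactants: 12 ethyl 2-{2,4-bis(benzyloxy)-6-[(2-pentyl-1,3-dioxolan-2-yl)methyl]phenyl}-2-oxoacetate
Product: 14 2,4-bis(benzyloxy)-6-[(2-pentyl-1,3-dioxolan-2-yl)methyl]benzoic acid, via lithium aryl glyoxylate 13 (not isolated)
Conditions: LiOH, THF/H2O, 0 °C; then 30% aq. H2O2, 0 °C to rt; Na2SO3 quench, cold 0.5 M HCl to pH 4
Reagents that add atoms: hydrogen peroxide, OO (one carboxyl oxygen of 14); lithium hydroxide, [Li+].[OH-] (lithium and one carboxylate oxygen of 13 only)
Why: Saponification of the activated α-keto ester, then oxidative decarboxylation of the α-keto acid: hydroperoxide adds to the ketone and the adduct fragments with loss of CO2. Ketal and benzyl ethers are inert to base and peroxide, and with the ketone masked no enolate can form.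

Step 8
Reactants: 14 2,4-bis(benzyloxy)-6-[(2-pentyl-1,3-dioxolan-2-yl)methyl]benzoic acid
Product: 15 2,4-dihydroxy-6-[(2-pentyl-1,3-dioxolan-2-yl)methyl]benzoic acid
Conditions: H2 (1 atm), 10% Pd/C, EtOAc, rt; used at once
Reagents that add atoms: none
Why: Hydrogenolysis of aryl benzyl ethers in a neutral aprotic solvent; the dioxolane and the carboxyl are untouched, and the acid is not heated or stored, to avoid decarboxylation and self-catalysed ketal opening.

Step 9
Reactants: 15 2,4-dihydroxy-6-[(2-pentyl-1,3-dioxolan-2-yl)methyl]benzoic acid
Product: 16 benzyl 2,4-dihydroxy-6-[(2-pentyl-1,3-dioxolan-2-yl)methyl]benzoate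
Conditions: BnBr (1.05 equiv), KHCO3, DMF, rt
Reagents that add atoms: benzyl bromide, BrCc1ccccc1
Why: Chemoselective O-alkylation of a carboxylate; bicarbonate deprotonates the carboxyl but not the phenols, so only the ester forms.

Step 10
Reactants: 14 2,4-bis(benzyloxy)-6-[(2-pentyl-1,3-dioxolan-2-yl)methyl]benzoic acid; 16 benzyl 2,4-dihydroxy-6-[(2-pentyl-1,3-dioxolan-2-yl)methyl]benzoate
Product: 17 benzyl 4-({2,4-bis(benzyloxy)-6-[(2-pentyl-1,3-dioxolan-2-yl)methyl]benzoyl}oxy)-2-hydroxy-6-[(2-pentyl-1,3-dioxolan-2-yl)methyl]benzoate
Conditions: DCC, DMAP (cat.), CH2Cl2, 0 °C to rt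
Reagents that add atoms: none
Why: Steglich esterification under neutral conditions that the ketals tolerate; the C4 hydroxyl of 16 is free and the more nucleophilic one, whereas the C2 hydroxyl is chelated to the ester carbonyl and shielded by it.

Step 11
Reactants: 17 benzyl 4-({2,4-bis(benzyloxy)-6-[(2-pentyl-1,3-dioxolan-2-yl)methyl]benzoyl}oxy)-2-hydroxy-6-[(2-pentyl-1,3-dioxolan-2-yl)methyl]benzoate
Product: 18 benzyl 4-{[2,4-bis(benzyloxy)-6-(2-oxoheptyl)benzoyl]oxy}-2-hydroxy-6-(2-oxoheptyl)benzoate
Conditions: PPTS, acetone/H2O, 50 °C
Reagents that add atoms: water, O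
Why: Mild acid-catalysed hydrolysis of two dialkyl ketone dioxolanes; the buffered acid should leave the aryl ester, the benzyl ester and the benzyl ethers intact and should be too weak to drive enol-lactone closure.

Step 12
Reactants: 18 benzyl 4-{[2,4-bis(benzyloxy)-6-(2-oxoheptyl)benzoyl]oxy}-2-hydroxy-6-(2-oxoheptyl)benzoate
Product: 19 4-{[2,4-dihydroxy-6-(2-oxoheptyl)benzoyl]oxy}-2-hydroxy-6-(2-oxoheptyl)benzoic acid
Conditions: H2 (1 atm), 10% Pd/C, EtOAc, rt
Reagents that add atoms: none
Why: Hydrogenolysis of two benzyl ethers and one benzyl ester under neutral conditions; the non-conjugated ketones and the depside ester are not reduced at ambient pressure and temperature.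

## Compound list

1 | 3,5-bis(benzyloxy)phenol | Oc1cc(OCc2ccccc2)cc(OCc2ccccc2)c1 | starting material
2 | 2-bromo-3,5-bis(benzyloxy)phenol | Oc1cc(OCc2ccccc2)cc(OCc2ccccc2)c1Br | intermediate
3 | [2-bromo-3,5-bis(benzyloxy)phenoxy]trimethylsilane | C[Si](C)(C)Oc1cc(OCc2ccccc2)cc(OCc2ccccc2)c1Br | intermediate
4 | lithium 3,5-bis(benzyloxy)-2-(trimethylsilyl)phenoxide | [Li+].[O-]c1cc(OCc2ccccc2)cc(OCc2ccccc2)c1[Si](C)(C)C | intermediate (not isolated)
5 | 3,5-bis(benzyloxy)-2-(trimethylsilyl)phenyl trifluoromethanesulfonate | C[Si](C)(C)c1c(OS(=O)(=O)C(F)(F)F)cc(OCc2ccccc2)cc1OCc1ccccc1 | intermediate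
6 | 2-heptanone | CCCCCC(C)=O | starting material
7 | diethyl oxalate | CCOC(=O)C(=O)OCC | starting material
8 | ethyl 2,4-dioxononanoate | CCCCCC(=O)CC(=O)C(=O)OCC | intermediate
9 | 3,5-bis(benzyloxy)benzyne (1,2-didehydro-3,5-bis(benzyloxy)benzene) | C1#CC(OCc2ccccc2)=CC(OCc2ccccc2)=C1 | intermediate (not isolated)
10 | caesium salt of ethyl 3,5-bis(benzyloxy)-8-hexanoyl-7-oxidobicyclo[4.2.0]octa-1,3,5-triene-7-carboxylate (both ring sp3 carbons are stereocentres; racemic, relative configuration uncontrolled and lost on ring opening) | [Cs+].CCCCCC(=O)C1c2cc(OCc3ccccc3)cc(OCc3ccccc3)c2C1([O-])C(=O)OCC | intermediate (not isolated)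
11 | ethyl 2-[2,4-bis(benzyloxy)-6-(2-oxoheptyl)phenyl]-2-oxoacetate | CCCCCC(=O)Cc1cc(OCc2ccccc2)cc(OCc2ccccc2)c1C(=O)C(=O)OCC | intermediate
12 | ethyl 2-{2,4-bis(benzyloxy)-6-[(2-pentyl-1,3-dioxolan-2-yl)methyl]phenyl}-2-oxoacetate | CCCCCC1(Cc2cc(OCc3ccccc3)cc(OCc3ccccc3)c2C(=O)C(=O)OCC)OCCO1 | intermediate
13 | lithium 2-{2,4-bis(benzyloxy)-6-[(2-pentyl-1,3-dioxolan-2-yl)methyl]phenyl}-2-oxoacetate | [Li+].CCCCCC1(Cc2cc(OCc3ccccc3)cc(OCc3ccccc3)c2C(=O)C([O-])=O)OCCO1 | intermediate (not isolated)
14 | 2,4-bis(benzyloxy)-6-[(2-pentyl-1,3-dioxolan-2-yl)methyl]benzoic acid | CCCCCC1(Cc2cc(OCc3ccccc3)cc(OCc3ccccc3)c2C(=O)O)OCCO1 | intermediate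
15 | 2,4-dihydroxy-6-[(2-pentyl-1,3-dioxolan-2-yl)methyl]benzoic acid | CCCCCC1(Cc2cc(O)cc(O)c2C(=O)O)OCCO1 | intermediate
16 | benzyl 2,4-dihydroxy-6-[(2-pentyl-1,3-dioxolan-2-yl)methyl]benzoate | CCCCCC1(Cc2cc(O)cc(O)c2C(=O)OCc2ccccc2)OCCO1 | intermediate
17 | benzyl 4-({2,4-bis(benzyloxy)-6-[(2-pentyl-1,3-dioxolan-2-yl)methyl]benzoyl}oxy)-2-hydroxy-6-[(2-pentyl-1,3-dioxolan-2-yl)methyl]benzoate | CCCCCC1(Cc2cc(OC(=O)c3c(OCc4ccccc4)cc(OCc4ccccc4)cc3CC3(CCCCC)OCCO3)cc(O)c2C(=O)OCc2ccccc2)OCCO1 | intermediate
18 | benzyl 4-{[2,4-bis(benzyloxy)-6-(2-oxoheptyl)benzoyl]oxy}-2-hydroxy-6-(2-oxoheptyl)benzoate | CCCCCC(=O)Cc1cc(OC(=O)c2c(OCc3ccccc3)cc(OCc3ccccc3)cc2CC(=O)CCCCC)cc(O)c1C(=O)OCc1ccccc1 | intermediate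
19 | 4-{[2,4-dihydroxy-6-(2-oxoheptyl)benzoyl]oxy}-2-hydroxy-6-(2-oxoheptyl)benzoic acid | CCCCCC(=O)Cc1cc(OC(=O)c2c(O)cc(O)cc2CC(=O)CCCCC)cc(O)c1C(=O)O | target

## Step count and risks

Total: 12 steps. Longest linear sequence: 11 steps (steps 1, 2, 3, 5, 6, 7, 8, 9, 10, 11, 12 from phenol 1). Step 4 is a one-step side branch.

**Step 5 (key step, proposed new method).** Three things may go wrong.
- The aryl anion may close on the ester carbon (five-membered ring) or on the C4 ketone instead of on C2, or be protonated before it closes.
- The strongly enolised diketo ester may react at oxygen.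
- The released benzylic enolate may condense with the glyoxylate, either by attack on the ester or by aldol closure with aromatisation.

The fallback uses the known insertion of arynes into the C–C bond of dialkyl malonates. It sets out from 5 and comes back at 14.
- Silyl triflate 5, diallyl malonate and CsF in MeCN should give prop-2-en-1-yl 2,4-bis(benzyloxy)-6-[2-oxo-2-(prop-2-en-1-yloxy)ethyl]benzoate F1, with the same orientation as in the main route.
- One equivalent of LiOH at 0 °C should hydrolyse only the unhindered aliphatic ester to 2-{3,5-bis(benzyloxy)-2-[(prop-2-en-1-yloxy)carbonyl]phenyl}acetic acid F2.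
- Amide coupling with N,O-dimethylhydroxylamine should give prop-2-en-1-yl 2,4-bis(benzyloxy)-6-{2-[methoxy(methyl)amino]-2-oxoethyl}benzoate F3.
- n-Pentylmagnesium bromide at −78 °C (Weinreb ketone synthesis; the di-ortho-substituted aryl ester is shielded) should give prop-2-en-1-yl 2,4-bis(benzyloxy)-6-(2-oxoheptyl)benzoate F4.
- Ketalisation as in step 6 should give prop-2-en-1-yl 2,4-bis(benzyloxy)-6-[(2-pentyl-1,3-dioxolan-2-yl)methyl]benzoate F5.
- Deallylation with Pd(PPh3)4 (zerovalent palladium) and morpholine should release acid 14.

**Step 1.** Bromination may occur at the position between the two benzyloxy groups, or twice, because all three free ring positions are activated by all three oxygens. The fallback replaces electrophilic substitution by directed ortho-metalation. It sets out from 1 and comes back at 5.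
- Phenol 1 and isopropyl isocyanate give 3,5-bis(benzyloxy)phenyl N-(propan-2-yl)carbamate F6.
- In situ N-silylation (TBSOTf, TMEDA), lithiation with n-BuLi/TMEDA at −78 °C between the carbamate and the benzyloxy group, and quenching with TMSCl give 3,5-bis(benzyloxy)-2-(trimethylsilyl)phenyl N-(propan-2-yl)carbamate F7.
- Carbamate cleavage with DBU and Et2NH followed by PhNTf2 in the same flask gives 5.

**Step 6.** The Lewis acid may trigger aldol closure of the side-chain ketone onto the glyoxylate ketone, or the glyoxylate ketone may be ketalised as well. The fallback removes the glyoxylate before any ketalisation. It sets out from 11 and comes back at 14.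
- LiOH and H2O2 at 0 °C convert 11 into 2,4-bis(benzyloxy)-6-(2-oxoheptyl)benzoic acid F8.
- Allyl bromide and KHCO3 in DMF give prop-2-en-1-yl 2,4-bis(benzyloxy)-6-(2-oxoheptyl)benzoate F4.
- Ketalisation gives prop-2-en-1-yl 2,4-bis(benzyloxy)-6-[(2-pentyl-1,3-dioxolan-2-yl)methyl]benzoate F5.
- Deallylation with Pd(PPh3)4 and morpholine gives 14.

**Step 10.** The di-ortho-substituted acid may be captured too slowly, so that the O-acylisourea rearranges to the N-acylurea. A ketal oxygen may take part at the activated carbonyl. Some acylation at the chelated hydroxyl cannot be excluded. The fallback uses a preformed, isolable acylating agent in place of in situ carbodiimide activation. It sets out from 14 and comes back at 17: cyanuric fluoride and pyridine convert 14 into 2,4-bis(benzyloxy)-6-[(2-pentyl-1,3-dioxolan-2-yl)methyl]benzoyl fluoride F9, which is small enough to react at a hindered carbonyl and acylates 16 in the presence of i-Pr2NEt and DMAP.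

**Step 11.** Under acid the freed ketone may close through its enol onto the neighbouring ester carbonyl. On ring B this would expel benzyl alcohol, and on ring A it would cleave the depside bond. The second dioxolane may also hydrolyse incompletely. The fallback reverses the order of unmasking. It sets out from 17 and comes back at 19: hydrogenolysis of 17 over Pd/C gives 4-({2,4-dihydroxy-6-[(2-pentyl-1,3-dioxolan-2-yl)methyl]benzoyl}oxy)-2-hydroxy-6-[(2-pentyl-1,3-dioxolan-2-yl)methyl]benzoic acid F10, whose own carboxyl should suffice to hydrolyse both dioxolanes in wet acetone at room temperature without added acid, giving 19.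

## Further compounds

F1 | step 5 | prop-2-en-1-yl 2,4-bis(benzyloxy)-6-[2-oxo-2-(prop-2-en-1-yloxy)ethyl]benzoate | C=CCOC(=O)Cc1cc(OCc2ccccc2)cc(OCc2ccccc2)c1C(=O)OCC=C
F2 | step 5 | 2-{3,5-bis(benzyloxy)-2-[(prop-2-en-1-yloxy)carbonyl]phenyl}acetic acid | OC(=O)Cc1cc(OCc2ccccc2)cc(OCc2ccccc2)c1C(=O)OCC=C
F3 | step 5 | prop-2-en-1-yl 2,4-bis(benzyloxy)-6-{2-[methoxy(methyl)amino]-2-oxoethyl}benzoate | CON(C)C(=O)Cc1cc(OCc2ccccc2)cc(OCc2ccccc2)c1C(=O)OCC=C
F4 | step 5 | prop-2-en-1-yl 2,4-bis(benzyloxy)-6-(2-oxoheptyl)benzoate | CCCCCC(=O)Cc1cc(OCc2ccccc2)cc(OCc2ccccc2)c1C(=O)OCC=C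
F5 | step 5 | prop-2-en-1-yl 2,4-bis(benzyloxy)-6-[(2-pentyl-1,3-dioxolan-2-yl)methyl]benzoate | CCCCCC1(Cc2cc(OCc3ccccc3)cc(OCc3ccccc3)c2C(=O)OCC=C)OCCO1
F6 | step 1 | 3,5-bis(benzyloxy)phenyl N-(propan-2-yl)carbamate | CC(C)NC(=O)Oc1cc(OCc2ccccc2)cc(OCc2ccccc2)c1
F7 | step 1 | 3,5-bis(benzyloxy)-2-(trimethylsilyl)phenyl N-(propan-2-yl)carbamate | CC(C)NC(=O)Oc1cc(OCc2ccccc2)cc(OCc2ccccc2)c1[Si](C)(C)C
F8 | step 6 | 2,4-bis(benzyloxy)-6-(2-oxoheptyl)benzoic acid | CCCCCC(=O)Cc1cc(OCc2ccccc2)cc(OCc2ccccc2)c1C(=O)O
F9 | step 10 | 2,4-bis(benzyloxy)-6-[(2-pentyl-1,3-dioxolan-2-yl)methyl]benzoyl fluoride | CCCCCC1(Cc2cc(OCc3ccccc3)cc(OCc3ccccc3)c2C(F)=O)OCCO1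
F10 | step 11 | 4-({2,4-dihydroxy-6-[(2-pentyl-1,3-dioxolan-2-yl)methyl]benzoyl}oxy)-2-hydroxy-6-[(2-pentyl-1,3-dioxolan-2-yl)methyl]benzoic acid | CCCCCC1(Cc2cc(OC(=O)c3c(O)cc(O)cc3CC3(CCCCC)OCCO3)cc(O)c2C(=O)O)OCCO1
A1 | alternative 1 | benzyl 2,4-dihydroxy-6-[(2-pentyl-1,3-dioxolan-2-yl)methyl]benzoate | CCCCCC1(Cc2cc(O)cc(O)c2C(=O)OCc2ccccc2)OCCO1
A2 | alternative 1 | 1-methoxy-1,3-bis(trimethylsilyloxy)buta-1,3-diene (geometry at C1 not specified) | C=C(O[Si](C)(C)C)C=C(OC)O[Si](C)(C)C
A3 | alternative 1 | benzyl 4-(2-pentyl-1,3-dioxolan-2-yl)but-2-ynoate | CCCCCC1(CC#CC(=O)OCc2ccccc2)OCCO1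
A4 | alternative 2 | 6,8-bis(benzyloxy)-3-pentyl-1H-isochromen-1-one | CCCCCC1=Cc2cc(OCc3ccccc3)cc(OCc3ccccc3)c2C(=O)O1
A5 | alternative 2 | 2,4-bis(benzyloxy)benzoic acid | OC(=O)c1ccc(OCc2ccccc2)cc1OCc1ccccc1
A6 | alternative 2 | dimethylsulfoxonium 2-oxoheptylide | CCCCCC(=O)C=S(C)(C)=O
A7 | alternative 2 | 2,4-bis(benzyloxy)-6-(2-oxoheptyl)benzoic acid | CCCCCC(=O)Cc1cc(OCc2ccccc2)cc(OCc2ccccc2)c1C(=O)O
A8 | alternative 3 | 2,4-dihydroxy-6-[(2-pentyl-1,3-dioxolan-2-yl)methyl]benzoic acid | CCCCCC1(Cc2cc(O)cc(O)c2C(=O)O)OCCO1
A9 | alternative 3 | 4-hydroxy-6-[2-oxo-3-(2-pentyl-1,3-dioxolan-2-yl)propyl]-2H-pyran-2-one | O=C1C=C(O)C=C(CC(=O)CC2(CCCCC)OCCO2)O1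
A10 | alternative 3 | potassium 3,5,7-trioxo-8-(2-pentyl-1,3-dioxolan-2-yl)octanoate | [K+].CCCCCC1(CC(=O)CC(=O)CC(=O)CC([O-])=O)OCCO1
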